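## Retrosynthetic overview

- **Feature:** in the central imidazole, C2 carries indole ring A, C4 carries the 6-bromoindole ring B, and C5 is the only CH carbon. C5–N1–C2 therefore maps onto an N-aroylglycine (glycine CH2 = C5), and N3–C4 maps onto an aldimine of the ring B aldehyde.
- **Key disconnection:** C4–C5 and C2–N3 together, a retro-(3+2) to the oxazolium-5-olate (münchnone) of an N-(4-methoxybenzyl)-N-aroylglycine and an N-tosylimine. CO2 and toluenesulfinic acid leave, and the ring becomes aromatic without an oxidant.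
- **Ring order:** both indole bicycles are bought. The oxazolium ring forms transiently, and the imidazole, the only ring built, is closed in the convergent step.
- **Design points:** both indole nitrogens are tosylated. The glycine acid is carried as a tert-butyl ester and freed by acid, so no hydroxide meets the 3-acyl-N-tosylindole. The dipole is made with a carbodiimide, because an acid anhydride would C-acylate a C4–H münchnone.
- **End game:** acidolysis of the N1 4-methoxybenzyl group while the indoles are still deactivated, then hydroxide cleavage of both tosyl groups.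

Key step: step 8

Remark: 16 and 17 are 1H-imidazoles whose N1–H/N3–H tautomers interconvert freely; both are drawn as the 4-(6-bromoindol-3-yl) tautomer of the target SMILES.

## Route

Step 1
Reactants: 1 4-methoxybenzylamine; 2 tert-butyl bromoacetate
Product: 3 tert-butyl N-(4-methoxybenzyl)glycinate
Conditions: 1 (2.5 equiv), K2CO3, MeCN, 0 °C → rt, 2 added dropwise
Reagents that add atoms: none
Why: SN2 N-alkylation of a primary amine by an α-bromo ester, in which the excess of 1 and the slow addition of 2 should hold back a second alkylation.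

Step 2
Reactants: 4 indole-3-carboxylic acid
Product: 5 1-tosylindole-3-carboxylic acid
Conditions: NaH (2.5 equiv), THF, 0 °C; TsCl (1.1 equiv), rt; then 1 M HCl
Reagents that add atoms: 4-toluenesulfonyl chloride, Cc1ccc(cc1)S(=O)(=O)Cl
Why: N-sulfonylation of the carboxylate/indolide dianion, whose nitrogen is the more nucleophilic site, while any mixed carboxylic–sulfonic anhydride is hydrolysed back to the acid in the work-up.

Step 3
Reactants: 5 1-tosylindole-3-carboxylic acid
Product: 6 1-tosylindole-3-carbonyl chloride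
Conditions: (COCl)2 (1.5 equiv), DMF (cat.), CH2Cl2, 0 °C → rt; evaporated and used crude
Reagents that add atoms: oxalyl chloride, O=C(Cl)C(=O)Cl
Why: Acid chloride formation through the chloroiminium (Vilsmeier-type) species from DMF and oxalyl chloride, conditions to which the N-sulfonylindole is inert.

Step 4
Reactants: 6 1-tosylindole-3-carbonyl chloride; 3 tert-butyl N-(4-methoxybenzyl)glycinate
Product: 7 tert-butyl N-(4-methoxybenzyl)-N-(1-tosylindole-3-carbonyl)glycinate
Conditions: Et3N (2 equiv), CH2Cl2, 0 °C → rt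
Reagents that add atoms: none
Why: Amide formation by addition–elimination of a secondary amine on an aroyl chloride, mild enough to leave the tert-butyl ester and the indole sulfonamide untouched.

Step 5
Reactants: 7 tert-butyl N-(4-methoxybenzyl)-N-(1-tosylindole-3-carbonyl)glycinate
Product: 8 N-(4-methoxybenzyl)-N-(1-tosylindole-3-carbonyl)glycine
Conditions: TFA/CH2Cl2 (1:2), rt
Reagents that add atoms: none
Why: Acidolysis of the tert-butyl ester (E1 loss of the tert-butyl cation as isobutene), which spares the hydroxide-sensitive 3-acyl-N-tosylindole and the N-(4-methoxybenzyl)amide, the latter needing hot acid to cleave.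

Step 6
Reactants: 9 6-bromoindole-3-carbaldehyde
Product: 10 6-bromo-1-tosylindole-3-carbaldehyde
Conditions: NaH (1.2 equiv), THF, 0 °C; TsCl (1.1 equiv), rt
Reagents that add atoms: 4-toluenesulfonyl chloride, Cc1ccc(cc1)S(=O)(=O)Cl
Why: N-sulfonylation of the indolide anion, which blocks the N–H and switches off the vinylogous-amide donation, so that the aldehyde becomes electrophilic enough for imine formation.

Step 7
Reactants: 10 6-bromo-1-tosylindole-3-carbaldehyde; 11 4-toluenesulfonamide
Product: 12 (E)-N-[(6-bromo-1-tosylindol-3-yl)methylidene]-4-methylbenzenesulfonamide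
Conditions: Ti(OEt)4 (2 equiv), THF, 65 °C; brine, Celite filtration, crystallisation
Reagents that add atoms: none
Why: Lewis-acid-mediated dehydrative condensation of an aldehyde with a sulfonamide, Ti(OEt)4 serving as activator and water scavenger, and the E aldimine being the only sterically accessible geometry.

Step 8
Reactants: 8 N-(4-methoxybenzyl)-N-(1-tosylindole-3-carbonyl)glycine; 12 (E)-N-[(6-bromo-1-tosylindol-3-yl)methylidene]-4-methylbenzenesulfonamide
Product: 15 1-(4-methoxybenzyl)-2-(1-tosylindol-3-yl)-4-(6-bromo-1-tosylindol-3-yl)imidazole, via münchnone 13 (not isolated), via bicyclic cycloadduct 14 (not isolated)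
Conditions: 12 (1.5 equiv), iPr2NEt (1.2 equiv), 4 Å MS, ClCH2CH2Cl, rt; iPrN=C=NiPr (DIC, 1.3 equiv) added over 4 h; then 60 °C
Reagents that add atoms: none
Why: The carbodiimide activates the carboxyl group of 8, the tertiary amide oxygen closes on it (5-exo-trig) and loss of the α-proton gives the oxazolium-5-olate 13, whose C2–N3–C4 unit is a cyclic azomethine ylide. Its enolate-like, unsubstituted C4 attacks the imine carbon of 12 while the sulfonamide nitrogen bonds to the cationic C2, a [π4s+π2s] 1,3-dipolar cycloaddition (or its stepwise Mannich/aminal-closure equivalent) that closes the five-membered N1–C2–N3–C4–C5 ring of 14 by forming C4–C5 and C2–N3 in one operation. Cycloreversion then expels CO2, the electron pair released at C2 pushes toluenesulfinate off N3, and loss of the C4 proton aromatises to 15, which is the known münchnone/N-sulfonylimine imidazole synthesis. The three stereocentres of 14 are all erased, so no stereocontrol is required. The selectivity needed is the orientation of dipole and imine: the most nucleophilic and least hindered terminus (C4–H of 13) should pair with the electrophilic imine carbon and give the 2,4-pattern, whereas the reverse pairing would give the 4,5-diaryl isomer with C2–H. A carbodiimide replaces an acid anhydride because a C4–H münchnone is C-acylated by anhydrides (Dakin–West reactivity), slow generation in the presence of excess 12 keeps 13 dilute so that it should be trapped before it self-acylates, the amine base holds the sulfinic acid away from the imine, and the aryl bromide and N-tosyl groups take no part.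

Step 9
Reactants: 15 1-(4-methoxybenzyl)-2-(1-tosylindol-3-yl)-4-(6-bromo-1-tosylindol-3-yl)imidazole
Product: 16 4-(6-bromo-1-tosylindol-3-yl)-2-(1-tosylindol-3-yl)-1H-imidazole
Conditions: TFA, anisole (10 equiv), 75 °C
Reagents that add atoms: none
Why: SN1-type acidolysis in which protonation at N3 turns the imidazole into a leaving group and anisole intercepts the 4-methoxybenzyl cation (Friedel–Crafts alkylation), while both indoles, still deactivated by their sulfonyl groups, should escape benzylation.

Step 10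
Reactants: 16 4-(6-bromo-1-tosylindol-3-yl)-2-(1-tosylindol-3-yl)-1H-imidazole
Product: 17 nortopsentin C
Conditions: KOH (10 equiv), THF/MeOH/H2O, 60 °C; aqueous work-up at pH 8
Reagents that add atoms: none
Why: Sulfonamide hydrolysis by attack of hydroxide at sulfur with the indolide as leaving group, the aryl bromide and the imidazole being inert and the water in the medium steering the sulfonyl groups to the tosylate salt rather than to a methylating sulfonate ester.

## Compound list

1 | 4-methoxybenzylamine | COc1ccc(CN)cc1 | starting material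
2 | tert-butyl bromoacetate | CC(C)(C)OC(=O)CBr | starting material
3 | tert-butyl N-(4-methoxybenzyl)glycinate | COc1ccc(CNCC(=O)OC(C)(C)C)cc1 | intermediate
4 | indole-3-carboxylic acid | O=C(O)c1c[nH]c2ccccc12 | starting material
5 | 1-tosylindole-3-carboxylic acid | Cc1ccc(cc1)S(=O)(=O)n1cc(C(=O)O)c2ccccc12 | intermediate
6 | 1-tosylindole-3-carbonyl chloride | Cc1ccc(cc1)S(=O)(=O)n1cc(C(=O)Cl)c2ccccc12 | intermediate
7 | tert-butyl N-(4-methoxybenzyl)-N-(1-tosylindole-3-carbonyl)glycinate | COc1ccc(CN(CC(=O)OC(C)(C)C)C(=O)c2cn(S(=O)(=O)c3ccc(C)cc3)c3ccccc23)cc1 | intermediate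
8 | N-(4-methoxybenzyl)-N-(1-tosylindole-3-carbonyl)glycine | O=C(O)CN(Cc1ccc(OC)cc1)C(=O)c1cn(S(=O)(=O)c2ccc(C)cc2)c2ccccc12 | intermediate
9 | 6-bromoindole-3-carbaldehyde | O=Cc1c[nH]c2cc(Br)ccc12 | starting material
10 | 6-bromo-1-tosylindole-3-carbaldehyde | O=Cc1cn(S(=O)(=O)c2ccc(C)cc2)c2cc(Br)ccc12 | intermediate
11 | 4-toluenesulfonamide | Cc1ccc(cc1)S(N)(=O)=O | starting material
12 | (E)-N-[(6-bromo-1-tosylindol-3-yl)methylidene]-4-methylbenzenesulfonamide | Cc1ccc(cc1)S(=O)(=O)/N=C/c1cn(S(=O)(=O)c2ccc(C)cc2)c2cc(Br)ccc12 | intermediate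
13 | münchnone: 3-(4-methoxybenzyl)-2-(1-tosylindol-3-yl)-1,3-oxazol-3-ium-5-olate | [O-]c1c[n+](Cc2ccc(OC)cc2)c(-c2cn(S(=O)(=O)c3ccc(C)cc3)c3ccccc23)o1 | intermediate
14 | bicyclic cycloadduct: 5-(6-bromo-1-tosylindol-3-yl)-7-(4-methoxybenzyl)-6-tosyl-1-(1-tosylindol-3-yl)-2-oxa-6,7-diazabicyclo[2.2.1]heptan-3-one (racemic, configuration at C5 not defined, all stereocentres lost on aromatisation) | O=C1OC2(c3cn(S(=O)(=O)c4ccc(C)cc4)c4ccccc34)N(Cc3ccc(OC)cc3)C1C(c1cn(S(=O)(=O)c3ccc(C)cc3)c3cc(Br)ccc13)N2S(=O)(=O)c1ccc(C)cc1 | intermediate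
15 | 1-(4-methoxybenzyl)-2-(1-tosylindol-3-yl)-4-(6-bromo-1-tosylindol-3-yl)imidazole | COc1ccc(Cn2cc(-c3cn(S(=O)(=O)c4ccc(C)cc4)c4cc(Br)ccc34)nc2-c2cn(S(=O)(=O)c3ccc(C)cc3)c3ccccc23)cc1 | intermediate
16 | 4-(6-bromo-1-tosylindol-3-yl)-2-(1-tosylindol-3-yl)-1H-imidazole | Cc1ccc(cc1)S(=O)(=O)n1cc(-c2c[nH]c(-c3cn(S(=O)(=O)c4ccc(C)cc4)c4ccccc34)n2)c2ccc(Br)cc12 | intermediate
17 | nortopsentin C, 4-(6-bromo-1H-indol-3-yl)-2-(1H-indol-3-yl)-1H-imidazole | Brc1ccc2c(-c3c[nH]c(-c4c[nH]c5ccccc45)n3)c[nH]c2c1 | target

## Step count and risks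

Total step count: 10.
Longest linear sequence: 7 steps (steps 2, 3, 4, 5, 8, 9 and 10, from indole-3-carboxylic acid 4).

**1. Step 8.**
- Risk: self-acylation and oligomerisation of the C4-unsubstituted dipole may outrun its capture by the imine, and the orientation of the addition may erode.
- Fallback: it sets out from imine 12 and acid chloride 6 and comes back at 16. It makes the same ring bonds one at a time, so the connectivity is fixed by construction and no N-benzyl group is needed.
- An aza-Henry addition of nitromethane to 12 (MeNO2, cat. Et3N, rt) should give racemic N-[1-(6-bromo-1-tosylindol-3-yl)-2-nitroethyl]-4-methylbenzenesulfonamide F1.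
- Zn/HCl in EtOH reduces the nitro group without touching the aryl bromide and gives N-[2-amino-1-(6-bromo-1-tosylindol-3-yl)ethyl]-4-methylbenzenesulfonamide F2.
- Acylation with 6 (Et3N, CH2Cl2) gives N-[2-(6-bromo-1-tosylindol-3-yl)-2-(tosylamino)ethyl]-1-tosylindole-3-carboxamide F3.
- Cyclodehydration with Ph3PO/Tf2O in CH2Cl2 closes the sulfonamide nitrogen onto the activated amide and gives 5-(6-bromo-1-tosylindol-3-yl)-1-tosyl-2-(1-tosylindol-3-yl)-4,5-dihydro-1H-imidazole F4.
- DBU in warm toluene eliminates toluenesulfinic acid, and tautomerisation delivers 16.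

**2. Step 9.**
- Risk: heterolysis of the N1–benzyl bond of the protonated imidazole may be sluggish, and the benzyl cation may be transferred back onto carbon during prolonged heating.
- Fallback: it sets out from acid chloride 6 and imine 12 and comes back at 16. It replaces the nitrogen substituent by the much more acid-labile 2,4-dimethoxybenzyl group, and therefore also replaces the acid-cleaved ester by a benzyl ester.
- 2,4-Dimethoxybenzylamine is alkylated with benzyl bromoacetate (K2CO3, MeCN) to benzyl N-(2,4-dimethoxybenzyl)glycinate F5.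
- Acylation with 6 gives benzyl N-(2,4-dimethoxybenzyl)-N-(1-tosylindole-3-carbonyl)glycinate F6.
- Hydrogenolysis (H2, Pd/C, EtOAc; this fragment holds no halogen) gives N-(2,4-dimethoxybenzyl)-N-(1-tosylindole-3-carbonyl)glycine F7.
- Under the conditions of step 8 this acid is dehydrated to 3-(2,4-dimethoxybenzyl)-2-(1-tosylindol-3-yl)-1,3-oxazol-3-ium-5-olate F8.
- F8 adds to 12 to give the 7-(2,4-dimethoxybenzyl) bicyclic cycloadduct F9. Loss of CO2 and toluenesulfinic acid then gives 1-(2,4-dimethoxybenzyl)-2-(1-tosylindol-3-yl)-4-(6-bromo-1-tosylindol-3-yl)imidazole F10.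
- TFA/anisole at rt to 40 °C should then release 16.

**3. Step 7.**
- Risk: the condensation may stay incomplete, and the imine may hydrolyse back during the aqueous titanium work-up.
- Fallback: it sets out from aldehyde 10 and sulfonamide 11 and comes back at 12. It goes through a crystalline, storable imine precursor instead of a direct dehydration.
- 10, 11 and sodium 4-toluenesulfinate in HCO2H/H2O at rt should precipitate racemic N-[(6-bromo-1-tosylindol-3-yl)(tosyl)methyl]-4-methylbenzenesulfonamide F11, which is collected by filtration.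
- Brief shaking with aqueous NaHCO3/CH2Cl2 eliminates sulfinate and releases 12 in the dried organic phase, ready for step 8.

## Further compounds

F1 | step 8 | N-[1-(6-bromo-1-tosylindol-3-yl)-2-nitroethyl]-4-methylbenzenesulfonamide (racemic) | O=[N+]([O-])CC(NS(=O)(=O)c1ccc(C)cc1)c1cn(S(=O)(=O)c2ccc(C)cc2)c2cc(Br)ccc12
F2 | step 8 | N-[2-amino-1-(6-bromo-1-tosylindol-3-yl)ethyl]-4-methylbenzenesulfonamide (racemic) | NCC(NS(=O)(=O)c1ccc(C)cc1)c1cn(S(=O)(=O)c2ccc(C)cc2)c2cc(Br)ccc12
F3 | step 8 | N-[2-(6-bromo-1-tosylindol-3-yl)-2-(tosylamino)ethyl]-1-tosylindole-3-carboxamide (racemic) | O=C(NCC(NS(=O)(=O)c1ccc(C)cc1)c1cn(S(=O)(=O)c2ccc(C)cc2)c2cc(Br)ccc12)c1cn(S(=O)(=O)c2ccc(C)cc2)c2ccccc12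
F4 | step 8 | 5-(6-bromo-1-tosylindol-3-yl)-1-tosyl-2-(1-tosylindol-3-yl)-4,5-dihydro-1H-imidazole (racemic) | Cc1ccc(cc1)S(=O)(=O)N1C(c2cn(S(=O)(=O)c3ccc(C)cc3)c3cc(Br)ccc23)CN=C1c1cn(S(=O)(=O)c2ccc(C)cc2)c2ccccc12
F5 | step 9 | benzyl N-(2,4-dimethoxybenzyl)glycinate | COc1ccc(CNCC(=O)OCc2ccccc2)c(OC)c1
F6 | step 9 | benzyl N-(2,4-dimethoxybenzyl)-N-(1-tosylindole-3-carbonyl)glycinate | COc1ccc(CN(CC(=O)OCc2ccccc2)C(=O)c2cn(S(=O)(=O)c3ccc(C)cc3)c3ccccc23)c(OC)c1
F7 | step 9 | N-(2,4-dimethoxybenzyl)-N-(1-tosylindole-3-carbonyl)glycine | COc1ccc(CN(CC(=O)O)C(=O)c2cn(S(=O)(=O)c3ccc(C)cc3)c3ccccc23)c(OC)c1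
F8 | step 9 | 3-(2,4-dimethoxybenzyl)-2-(1-tosylindol-3-yl)-1,3-oxazol-3-ium-5-olate | [O-]c1c[n+](Cc2ccc(OC)cc2OC)c(-c2cn(S(=O)(=O)c3ccc(C)cc3)c3ccccc23)o1
F9 | step 9 | 7-(2,4-dimethoxybenzyl) bicyclic cycloadduct: 5-(6-bromo-1-tosylindol-3-yl)-7-(2,4-dimethoxybenzyl)-6-tosyl-1-(1-tosylindol-3-yl)-2-oxa-6,7-diazabicyclo[2.2.1]heptan-3-one (racemic, configuration at C5 not defined) | O=C1OC2(c3cn(S(=O)(=O)c4ccc(C)cc4)c4ccccc34)N(Cc3ccc(OC)cc3OC)C1C(c1cn(S(=O)(=O)c3ccc(C)cc3)c3cc(Br)ccc13)N2S(=O)(=O)c1ccc(C)cc1
F10 | step 9 | 1-(2,4-dimethoxybenzyl)-2-(1-tosylindol-3-yl)-4-(6-bromo-1-tosylindol-3-yl)imidazole | COc1ccc(Cn2cc(-c3cn(S(=O)(=O)c4ccc(C)cc4)c4cc(Br)ccc34)nc2-c2cn(S(=O)(=O)c3ccc(C)cc3)c3ccccc23)c(OC)c1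
F11 | step 7 | N-[(6-bromo-1-tosylindol-3-yl)(tosyl)methyl]-4-methylbenzenesulfonamide (racemic) | Cc1ccc(cc1)S(=O)(=O)NC(c1cn(S(=O)(=O)c2ccc(C)cc2)c2cc(Br)ccc12)S(=O)(=O)c1ccc(C)cc1
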